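Count in molar of partner: each turn of a step with partner on its left takes one of it, so ask who gets how many.

    second substrate + partner → second product (k1 = 6.1 /M/s)
    2 third substrate → self-condensation product (k2 = 0.050 /M/s)
    third substrate + partner → third product (k3 = 0.024 /M/s)
    starting material + partner → target (k4 = 0.61 /M/s)

starting material 0.16 M; partner 0.112 M; second substrate 0.0320 M; third substrate 0.0800 M; time 30 s

- at 30 s, what has stopped the reaction, if anything has (it is still moving / all of the starting material has reacted / the partner has run out first)
- amount of target at 30 s, in percent of the starting material charged
- amount of target if the flask were left three thousand times as long, in percent of the starting material charged

- a doubled species enters its step squared and goes two at a time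
- the reaction counts as stopped when no species that holds the starting material changes by six tenths of a point or more over the second half of the time
- run time (flask): 30 s

This is my own reckoning, the run in slow motion. Watch the partner.

1. First instants. With partner as charged, the second substrate has a half-life of 1.0 s by its step alone. At the start the starting material takes partner at 0.50 of the second substrate's rate, but the second substrate's constant is ten times larger. Both meet the same partner, so the fraction of second substrate left is the fraction of starting material left raised to the power 10.0. With half of the starting material left, that is 0.0977%.

2. Middle. So take the second substrate's whole charge off the partner at once. This gives b = 50.0%, the partner budget: partner charged less second substrate charged, over starting material charged. The charges without that deduction would allow 70.0%. From here the partner is the limiting reagent. Starting material and budgeted partner fall together, and their difference D = 0.0800 M stays constant. The ratio of budgeted partner to starting material at time t is ρ = b·exp(−k·D·t), with k the constant of the target's step, and the target is (b − ρ)/(1 − ρ) of the charge.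

3. End. This gives 34.2% at 15.0 s and 43.5% at 30 s. That is a gain of 9.3 percentage points over the second half, so I say the flask is still moving.

4. Long run. At the start the third substrate takes 1.97% as much partner as the starting material does. Carrying that start share through the run is a rough step, and it gives my estimate of 49.0% for the long run.

The forecast says that at 30 s it is still moving, with 43.4% of target, and gives 48.8% in the long run. Its ground: “the reaction is still moving and will stop only when the partner runs out”. My figures of 43.5% and 49.0% lie close to these but are not the same.

In the simulation, at 30 s it is still moving, with 43.3% of target, and the long run gives 48.8%, which is 1.2 points under b. Partner use by the starting material over that by the second substrate goes from 0.50 at the start to 4.5 at 5.77 s and 82 at 30.0 s. In the neighbour flask with 0.27 M of starting material, b is 29.6%, and at 30.0 s that flask holds 29.1% of target with 1.2% of its partner left.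

(The constants are assumed; the run is a simulation.)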